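**Assumptions (one line each):** The SMILES gives 2S at chromene C2 and 5R at butenolide C5, with the trisubstituted alkene E. (S)-(+)-Linalool and (R)-epichlorohydrin are the two purchased chiral starting materials.

## Retrosynthetic overview
1. Phenol is unmasked last. The butenolide comes from an α-alkylated γ-lactone by selenoxide syn-elimination (a pericyclic Ei step). The lactone comes from a terminal epoxide plus the acetic acid dianion.
2. The butenolide C5 stereocentre comes from (R)-epichlorohydrin, opened with isopropenyl Grignard/Cu. The resulting methallyl epoxide is joined to the chromene chain by E-selective cross-metathesis, which forms C(CH3)=CH.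
3. The 2H-chromene ring closes by RCM of an o-vinylaryl tertiary allylic ether. This is a ruthenacyclobutane [2+2]/retro-[2+2] ring closure. The quaternary C2 is the carbinol carbon of (S)-linalool, arylated by SNAr of its alkoxide so the C–O bond is never broken.
4. The aryl fluoride comes from 4-fluoro-3-methylphenol by TIPS protection and ortho-lithiation/formylation. The 3-butenyl arm comes from linalool by ozonolysis and Wittig methylenation.
5. Ring order: pyran of the chromene (RCM), then γ-lactone, then the butenolide C=C.

## Route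

**Step 1**
Reactants: 1 (S)-linalool
Product: 2 (S)-4-hydroxy-4-methylhex-5-enal
Conditions: O3, CH2Cl2, –78 °C (1.0 equiv); then PPh3
Reagents that add atoms: ozone [O-][O+]=O
Why: Ozone (1,3-dipolar cycloaddition/cycloreversion) attacks the more electron-rich trisubstituted alkene faster than the vinyl group. The carbinol stereocentre is untouched.

**Step 2**
Reactants: 2
Product: 3 (S)-3-methylhepta-1,6-dien-3-ol
Conditions: Ph3P=CH2 (from Ph3PCH3Br, KOtBu), THF, 0 °C
Reagents that add atoms: methylenetriphenylphosphorane C=P(c1ccccc1)(c1ccccc1)c1ccccc1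
Why: Wittig methylenation converts CHO to CH=CH2 and leaves the tertiary stereocentre alone. This gives the terminal alkene needed for the later cross-metathesis.

**Step 3**
Reactants: 4 (4-fluoro-3-methylphenol)
Product: 5 (4-fluoro-3-methylphenyl triisopropylsilyl ether)
Conditions: TIPSCl, imidazole, DMF, rt
Reagents that add atoms: TIPSCl CC(C)[Si](Cl)(C(C)C)C(C)C
Why: Silylation gives a base-stable phenol protecting group. Its bulk also disfavours lithiation next to oxygen in step 4.

**Step 4**
Reactants: 5
Product: 6 (2-fluoro-3-methyl-5-(triisopropylsilyloxy)benzaldehyde)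
Conditions: s-BuLi, TMEDA, THF, –78 °C; then DMF
Reagents that add atoms: DMF CN(C)C=O
Why: Directed ortho-metalation. Fluorine directs to C5, the only H ortho to F, and the bulky OTIPS suppresses metalation ortho to O. DMF then gives the aldehyde, which is ortho to F.

**Step 5**
Reactants: 3 and 6
Product: 7 (2-[(S)-3-methylhepta-1,6-dien-3-yloxy]-3-methyl-5-(TIPSO)benzaldehyde)
Conditions: 3, KHMDS, THF, 0 °C; then 6, 0 → 50 °C
Reagents that add atoms: none (KHMDS only removes H)
Why: SNAr addition–elimination at the C–F carbon, activated by the ortho-CHO. The carbinol C–O bond is never cleaved, so the tertiary stereocentre is retained. This is the chromene C2 centre, 2S.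

**Step 6**
Reactants: 8 ((R)-epichlorohydrin), 9 (isopropenylmagnesium bromide)
Product: 10 (R)-1-chloro-4-methylpent-4-en-2-ol
Conditions: 9, CuI (10 mol%), THF, –30 °C
Reagents that add atoms: 9 C=C(C)[Mg]Br (numbered reactant)
Why: Cu-catalysed SN2 opening at the terminal epoxide CH2. The stereocentre carries no bond change, so it stays R.

**Step 7**
Reactants: 10
Product: 11 (R)-2-(2-methylallyl)oxirane
Conditions: NaOH (aq), Et2O, 0 °C → rt
Reagents that add atoms: none
Why: Intramolecular Williamson (3-exo-tet) at CH2Cl. The carbinol stereocentre is untouched.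

**Step 8**
Reactants: 7 and 11 (3 equiv)
Product: 12 (aldehyde bearing the E-trisubstituted alkene and the epoxide)
Conditions: Hoveyda–Grubbs II (5 mol%), CH2Cl2, 40 °C (ethylene vented)
Reagents that add atoms: 11 (numbered reactant)
Why: Cross-metathesis (ruthenacyclobutane [2+2]/retro-[2+2]) of the unhindered butenyl alkene with the methallyl alkene. It gives mainly the thermodynamic E-alkene. The tertiary vinyl group is too hindered to react.

**Step 9**
Reactants: 12
Product: 13 (o-vinylaryl ether)
Conditions: Ph3PCH3Br, KOtBu, THF, 0 °C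
Reagents that add atoms: methylenetriphenylphosphorane C=P(c1ccccc1)(c1ccccc1)c1ccccc1
Why: Wittig methylenation of the aryl CHO. The epoxide and the ether are inert, and no stereocentre changes.

**Step 10**
Reactants: 13
Product: 14 (2H-chromene epoxide)
Conditions: Grubbs II (5 mol%), CH2Cl2 (5 mM), 40 °C, dark
Reagents that add atoms: none (ethylene lost)
Why: Ring-closing metathesis between the styrenyl and the tertiary-allylic vinyl groups forms the six-membered pyran via a ruthenacyclobutane ([2+2]/retro-[2+2]). Neither stereocentre is involved. The trisubstituted alkene does not react.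

**Step 11**
Reactants: 14 and 15 (acetic acid)
Product: 16 ((S)-lactone: 5-substituted dihydrofuran-2(3H)-one)
Conditions: AcOH (3 equiv), LDA (6 equiv), THF, 0 °C; then 14, 0 °C → rt; then PPTS (cat.), PhH, 50 °C
Reagents that add atoms: 15 CC(=O)O (numbered reactant)
Why: The acetic acid dianion opens the epoxide by SN2 at the terminal CH2, and the γ-hydroxy acid lactonises. The carbinol carbon keeps its configuration, which is C5-S.

**Step 12**
Reactants: 16 and 17 (5-bromo-2-methylpent-2-ene)
Product: 18 (3-(4-methylpent-3-enyl)lactone; C3 epimers)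
Conditions: LDA, THF, –78 °C; then 17, DMPU, –78 → –20 °C
Reagents that add atoms: 17 CC(C)=CCCBr (numbered reactant)
Why: Lactone enolate C-alkylation. The new C3 stereocentre is a mixture and is erased in step 14.

**Step 13**
Reactants: 18
Product: 19 (α-phenylseleno lactone)
Conditions: LDA, THF, –78 °C; then PhSeCl (1.0 equiv)
Reagents that add atoms: PhSeCl Cl[Se]c1ccccc1
Why: The enolate reacts with PhSeCl faster than the alkenes do. The quaternary Se-bearing carbon sets up the elimination.

**Step 14**
Reactants: 19
Product: 20 (TIPS-protected tuberatolide B)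
Conditions: NaIO4, NaHCO3, THF/H2O, 0 °C → rt (i-Pr2NH as PhSeOH scavenger)
Reagents that add atoms: none
Why: Oxidation to the selenoxide, then syn-elimination (Ei, five-membered cyclic TS) with the ring C4–H. This gives the conjugated butenolide. C5 is not involved, and the C3 centre is destroyed.

**Step 15**
Reactants: 20
Product: 21 (tuberatolide B)
Conditions: TBAF (1.2 equiv) buffered with AcOH (1.2 equiv), THF, 0 °C
Reagents that add atoms: none
Why: Fluoride removes the aryl TIPS group. The buffer limits base-induced epimerisation at the γ-H of the butenolide.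

## Compound list
1 | (S)-(+)-linalool | C=C[C@@](C)(O)CCC=C(C)C | starting material
2 | (S)-4-hydroxy-4-methylhex-5-enal | C=C[C@@](C)(O)CCC=O | intermediate
3 | (S)-3-methylhepta-1,6-dien-3-ol | C=C[C@@](C)(O)CCC=C | intermediate
4 | 4-fluoro-3-methylphenol | Cc1cc(O)ccc1F | starting material
5 | (4-fluoro-3-methylphenoxy)triisopropylsilane | Cc1cc(O[Si](C(C)C)(C(C)C)C(C)C)ccc1F | intermediate
6 | 2-fluoro-3-methyl-5-(TIPSO)benzaldehyde | Cc1cc(O[Si](C(C)C)(C(C)C)C(C)C)cc(C=O)c1F | intermediate
7 | aryl tertiary ether aldehyde | C=C[C@@](C)(Oc1c(C)cc(O[Si](C(C)C)(C(C)C)C(C)C)cc1C=O)CCC=C | intermediate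
8 | (R)-epichlorohydrin | ClC[C@H]1CO1 | starting material
9 | isopropenylmagnesium bromide | C=C(C)[Mg]Br | starting material
10 | (R)-1-chloro-4-methylpent-4-en-2-ol | C=C(C)C[C@@H](O)CCl | intermediate
11 | (R)-2-(2-methylallyl)oxirane | C=C(C)C[C@@H]1CO1 | intermediate
12 | E-alkene aldehyde epoxide | C=C[C@@](C)(Oc1c(C)cc(O[Si](C(C)C)(C(C)C)C(C)C)cc1C=O)CC/C=C(\C)C[C@@H]1CO1 | intermediate
13 | o-vinyl analogue of 12 | C=C[C@@](C)(Oc1c(C)cc(O[Si](C(C)C)(C(C)C)C(C)C)cc1C=C)CC/C=C(\C)C[C@@H]1CO1 | intermediate
14 | 2H-chromene epoxide | C1O[C@@H]1C/C(C)=C/CC[C@@]2(C)C=Cc3cc(O[Si](C(C)C)(C(C)C)C(C)C)cc(C)c3O2 | intermediate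
15 | acetic acid | CC(=O)O | starting material
16 | γ-lactone | O=C1CC[C@@H](C/C(C)=C/CC[C@@]2(C)C=Cc3cc(O[Si](C(C)C)(C(C)C)C(C)C)cc(C)c3O2)O1 | intermediate
17 | 5-bromo-2-methylpent-2-ene | CC(C)=CCCBr | starting material
18 | 3-alkylated lactone (C3 epimers) | O=C1C(CCC=C(C)C)C[C@@H](C/C(C)=C/CC[C@@]2(C)C=Cc3cc(O[Si](C(C)C)(C(C)C)C(C)C)cc(C)c3O2)O1 | intermediate
19 | α-phenylseleno lactone | O=C1C(CCC=C(C)C)([Se]c2ccccc2)C[C@@H](C/C(C)=C/CC[C@@]2(C)C=Cc3cc(O[Si](C(C)C)(C(C)C)C(C)C)cc(C)c3O2)O1 | intermediate
20 | TIPS-tuberatolide B | CC(C)=CCCC1=C[C@@H](C/C(C)=C/CC[C@@]2(C)C=Cc3cc(O[Si](C(C)C)(C(C)C)C(C)C)cc(C)c3O2)OC1=O | intermediate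
21 | tuberatolide B | CC(C)=CCCC1=C[C@@H](C/C(C)=C/CC[C@@]2(C)C=Cc3cc(O)cc(C)c3O2)OC1=O | target

**Total steps:** 15. **Longest linear sequence:** 11 (1 → 2 → 3 → 7 → 12 → 13 → 14 → 16 → 18 → 19 → 20 → 21, counting step 15).

**Three steps most likely to fail**
1. **Step 8 (cross-metathesis of a terminal alkene with a 1,1-disubstituted alkene).** Yield and E/Z ratio are the concern. Fallback: change to Julia–Lythgoe olefination. Ozonolyse the butenyl arm of 7 to its aldehyde and couple it with the phenyl sulfone made from (R)-epichlorohydrin plus lithiated ethyl phenyl sulfide. Then reductively eliminate the resulting β-acyloxy sulfone.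
2. **Step 5 (SNAr of a hindered tertiary alkoxide at a di-ortho-substituted aryl fluoride).** Fallback: build the chromane instead. Hydroborate the vinyl of 3 with 9-BBN and Suzuki-couple it to a 2-bromo-6-methyl-4-(silyloxy)aryl halide. Then close the ring by intramolecular Pd- or Cu-catalysed O-arylation of the tertiary alcohol, and dehydrogenate with DDQ to the chromene. The carbinol stereocentre is retained throughout.
3. **Step 14 (endo versus exo selenoxide elimination, and γ-epimerisation).** Fallback: dehydrogenate the unsubstituted lactone 16 first (selenation and oxidation). Then iodinate at C3 (I2, pyridine) and install the side chain by Negishi coupling with (4-methylpent-3-enyl)zinc bromide.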